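**Plan**

- **Enabling feature:** in ring A the carbon bearing the sulfate oxygen lies between the carbon bonded to ring B and a ring CH. Cutting its two ring C–C bonds removes it as CO and leaves a five-carbon 3-acyloxy-1,4-enyne that already holds the other two ring A oxygens (para as ester, ortho as enol ether).
- **Other cuts, in retrosynthetic order:** O–S (sulfate), propargylic C–C (ethynyl Grignard), enol-ether C=C (Horner–Wadsworth–Emmons), ring B–CHO (Vilsmeier–Haack), ring B–ring C (Ullmann).
- **Forward order:** rings B and C both come from phloroglucinol and are joined first, the chain is then grown on ring B, and ring A is closed last around CO.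
- **Endgame:** ring A is formed with three different oxygens (free OH from CO, OBn, OPiv), so sulfation needs no selectivity. One saponification and one hydrogenolysis finish the route.
- **Stereochemistry:** the target has no stereocentre. The propargylic centre is racemic and disappears on aromatisation, so only the Z enol-ether geometry, set in the olefination, has to be right.

Key step: step 11

Remark on the chemistry: the target SMILES carries no axial descriptor, so the hindered ring A–ring B axis is left uncontrolled (racemic if it proves configurationally stable).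
Remark on the chemistry: the sulfate monoesters of the last three steps are drawn as free hydrogen sulfates, as the target is, but would be handled as pyridinium or sodium salts until the final cation exchange.
Abbreviations: Bn = benzyl, Piv = pivaloyl, Ar = 2,4,6-tris(benzyloxy)-3-[2,4,6-tris(benzyloxy)phenyl]phenyl (rings B and C, fully benzylated).

Step 1
Reactants: 1 phloroglucinol; 2 benzyl bromide (3.3 equiv)
Product: 3 1,3,5-tris(benzyloxy)benzene
Conditions: K2CO3, DMF, rt → 60 °C
Reagents that add atoms: benzyl bromide 2, BrCc1ccccc1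
Why: Williamson ether synthesis, in which carbonate in a dipolar aprotic solvent keeps the phloroglucinol anions reacting mainly at oxygen, and the C-benzylated by-products typical of this substrate should be removed by crystallisation.

Step 2
Reactants: 3 1,3,5-tris(benzyloxy)benzene
Product: 4 1,3,5-tris(benzyloxy)-2-iodobenzene
Conditions: NIS (1.0 equiv), MeCN/CH2Cl2, 0 °C → rt, dark
Reagents that add atoms: N-iodosuccinimide, O=C1CCC(=O)N1I
Why: Electrophilic aromatic iodination, in which the three free positions of 3 are equivalent and strongly activated, and the first iodine slows a second attack, so one equivalent should stop at the mono-iodide.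

Step 3
Reactants: 4 1,3,5-tris(benzyloxy)-2-iodobenzene (two molecules)
Product: 5 2,2',4,4',6,6'-hexakis(benzyloxy)-1,1'-biphenyl
Conditions: activated Cu powder (5 equiv), DMF, 150 °C, argon
Reagents that add atoms: none
Why: Classical Ullmann reductive homocoupling, the established entry to 2,2',4,4',6,6'-hexaalkoxybiphenyls from 2-iodo-1,3,5-trialkoxybenzenes, which tolerates four ortho substituents and benzyl ethers and needs no second coupling partner.

Step 4
Reactants: 5 2,2',4,4',6,6'-hexakis(benzyloxy)-1,1'-biphenyl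
Product: 7 Ar-CHO (2,4,6-tris(benzyloxy)-3-[2,4,6-tris(benzyloxy)phenyl]benzaldehyde), via aryl iminium dichlorophosphate 6 (not isolated)
Conditions: POCl3 (0.95 equiv), DMF (3 equiv), ClCH2CH2Cl, 0 → 60 °C; then ice/H2O
Reagents that add atoms: N,N-dimethylformamide, CN(C)C=O; water, O
Why: Vilsmeier–Haack formylation, in which all four free positions of 5 are equivalent and lie between two benzyloxy groups, the cationic iminium group of 6 shuts down its own ring, and a slight deficit of reagent with recovery of 5 should hold back attack on the other ring.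

Step 5
Reactants: 8 triethyl phosphonoacetate
Product: 9 ethyl 2-diazo-2-(diethoxyphosphoryl)acetate
Conditions: NaH, THF, 0 °C; 4-acetamidobenzenesulfonyl azide, 0 °C → rt
Reagents that add atoms: 4-acetamidobenzenesulfonyl azide, CC(=O)Nc1ccc(cc1)S(=O)(=O)N=[N+]=[N-]
Why: Regitz diazo transfer, in which the anion of the doubly activated methylene group attacks the terminal azide nitrogen and the adduct collapses to the diazo compound and the sulfonamide.

Step 6
Reactants: 9 ethyl 2-diazo-2-(diethoxyphosphoryl)acetate; 10 benzyl alcohol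
Product: 11 racemic ethyl 2-(benzyloxy)-2-(diethoxyphosphoryl)acetate
Conditions: Rh2(OAc)4 (1 mol%), toluene, 90 °C
Reagents that add atoms: benzyl alcohol 10, OCc1ccccc1
Why: Rhodium-carbenoid O–H insertion, in which Rh2(OAc)4 expels N2 from 9 and the electrophilic carbenoid is captured by the alcohol oxygen; the new stereocentre is racemic and is erased in step 7.

Step 7
Reactants: 7 Ar-CHO; 11 ethyl 2-(benzyloxy)-2-(diethoxyphosphoryl)acetate
Product: 12 ethyl (Z)-2-(benzyloxy)-3-Ar-prop-2-enoate
Conditions: NaH, THF, 0 → 50 °C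
Reagents that add atoms: none
Why: Horner–Wadsworth–Emmons olefination with a 2-alkoxyphosphonoacetate, a standard route to 2-alkoxyacrylates, in which reversible addition to the hindered aldehyde should favour the Z enol ether (bulky aryl trans to the ester), and any E isomer would be removed by chromatography.

Step 8
Reactants: 12 ethyl (Z)-2-(benzyloxy)-3-Ar-prop-2-enoate
Product: 13 (Z)-2-(benzyloxy)-3-Ar-prop-2-en-1-ol
Conditions: i-Bu2AlH (2.5 equiv), CH2Cl2, −78 → −20 °C; aq. potassium sodium tartrate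
Reagents that add atoms: none
Why: Hydride reduction of an α,β-unsaturated ester with i-Bu2AlH, which adds 1,2 twice to give the allylic alcohol and leaves the enol-ether double bond and its geometry alone.

Step 9
Reactants: 13 (Z)-2-(benzyloxy)-3-Ar-prop-2-en-1-ol
Product: 14 (Z)-2-(benzyloxy)-3-Ar-prop-2-enal
Conditions: activated MnO2 (15 equiv), CH2Cl2, rt
Reagents that add atoms: none
Why: MnO2 oxidation of an allylic alcohol, a neutral heterogeneous method that is selective for allylic alcohols and should spare the enol ether and the benzyl ethers.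

Step 10
Reactants: 14 (Z)-2-(benzyloxy)-3-Ar-prop-2-enal; 15 ethynylmagnesium bromide; 16 pivaloyl chloride
Product: 18 racemic (Z)-4-(benzyloxy)-5-Ar-pent-4-en-1-yn-3-yl pivalate, via bromomagnesium alkoxide 17 (not isolated)
Conditions: 15 (1.5 equiv), THF, −20 → 0 °C; then 16 (3 equiv), DMAP (10 mol%), 0 °C → rt; aq. NaHCO3, Et3N-deactivated silica
Reagents that add atoms: ethynylmagnesium bromide 15, C#C[Mg]Br; pivaloyl chloride 16, CC(C)(C)C(=O)Cl
Why: 1,2-Addition of an alkynyl Grignard reagent to an enal, followed by O-acylation of the magnesium alkoxide in the same flask, which avoids handling the acid-sensitive allylic-propargylic alcohol; the new stereocentre is deliberately racemic because it becomes sp2 in step 11.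

Step 11
Reactants: 18 racemic (Z)-4-(benzyloxy)-5-Ar-pent-4-en-1-yn-3-yl pivalate; 19 carbon monoxide
Product: 22 3-(benzyloxy)-5-(pivaloyloxy)-2-Ar-phenol, via dienylketene 20 (not isolated), via cyclohexadienone 21 (not isolated)
Conditions: [RhCl(CO)2]2 (5 mol%), CO (80 atm), CH2Cl2, 80 °C, autoclave
Reagents that add atoms: carbon monoxide 19, [C-]#[O+]
Why: Monovalent rhodium binds the terminal alkyne, the pivalate carbonyl oxygen attacks the inner alkyne carbon and the ester shifts 1,2, which leaves a rhodium vinylcarbene at the former alkyne terminus in conjugation with the enol ether. CO inserts into the Rh=C bond to give dienylketene 20, whose ketene carbon closes onto the aryl-bearing alkene carbon by 6π electrocyclisation (a formal [5+1] closure of six-membered ring A, with both new C–C bonds at the CO carbon), and dienone 21 enolises to phenol 22. The closest known reaction is the [RhCl(CO)2]2-catalysed [5+1] carbonylation of 3-acyloxy-1,4-enynes to resorcinol monoesters, from which this case departs only in the alkoxy group on the alkene and the size of the aryl group. No stereocentre survives, since the racemic propargylic carbon becomes sp2 in the acyloxy shift and the transient sp3 carbon of 21 is lost on enolisation. The step needs the 1,2-shift rather than the 1,3-shift, which the unsubstituted alkyne terminus secures, and CO capture ahead of carbene cyclopentannulation, which the high CO pressure secures; together these place the free hydroxyl ortho to the ring A–ring B bond, the benzyl ether on the other ortho carbon and the pivalate para. The Z enol ether turns the biaryl outward in the closing triene, and its oxygen makes the alkene terminus more nucleophilic toward the ketene carbon.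

Step 12
Reactants: 22 3-(benzyloxy)-5-(pivaloyloxy)-2-Ar-phenol
Product: 23 3-(benzyloxy)-5-(pivaloyloxy)-2-Ar-phenyl hydrogen sulfate
Conditions: SO3·pyridine (5 equiv), pyridine, 50 °C
Reagents that add atoms: sulfur trioxide–pyridine complex, [O-]S(=O)(=O)[n+]1ccccc1
Why: O-Sulfonation of a phenol with SO3·pyridine, in which 22 has a single free hydroxyl, so the sulfate can only land on the CO-derived oxygen, and gentle heating with excess reagent should overcome shielding by the neighbouring biaryl.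

Step 13
Reactants: 23 3-(benzyloxy)-5-(pivaloyloxy)-2-Ar-phenyl hydrogen sulfate
Product: 24 3-(benzyloxy)-5-hydroxy-2-Ar-phenyl hydrogen sulfate
Conditions: NaOH (5 equiv), MeOH/THF/H2O, 40 °C; then dilute HCl to pH 7, 0 °C
Reagents that add atoms: none
Why: Saponification, in which hydroxide attacks the aryl pivalate at its acyl carbon, whereas the anionic sulfate monoester repels nucleophiles and benzyl ethers are inert to base, so only the para oxygen of ring A should be freed.

Step 14
Reactants: 24 3-(benzyloxy)-5-hydroxy-2-Ar-phenyl hydrogen sulfate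
Product: 25 target, 3,5-dihydroxy-2-{2,4,6-trihydroxy-3-(2,4,6-trihydroxyphenyl)phenyl}phenyl hydrogen sulfate
Conditions: H2 (1 atm), 10% Pd/C, MeOH/THF/H2O, rt; then strongly acidic cation-exchange resin (H+ form), H2O, 0 °C, freeze-drying
Reagents that add atoms: none
Why: Catalytic hydrogenolysis of all seven benzyl ethers under neutral conditions, to which aryl sulfate salts are stable, after which brief cold contact with the acid resin exchanges sodium for a proton and gives the target in the form drawn.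

**Compound list**

1 | phloroglucinol | Oc1cc(O)cc(O)c1 | starting material
2 | benzyl bromide | BrCc1ccccc1 | starting material
3 | 1,3,5-tris(benzyloxy)benzene | c1(OCc2ccccc2)cc(OCc2ccccc2)cc(OCc2ccccc2)c1 | intermediate
4 | 1,3,5-tris(benzyloxy)-2-iodobenzene | Ic1c(OCc2ccccc2)cc(OCc2ccccc2)cc1OCc1ccccc1 | intermediate
5 | 2,2',4,4',6,6'-hexakis(benzyloxy)-1,1'-biphenyl | c1(-c2c(OCc3ccccc3)cc(OCc3ccccc3)cc2OCc2ccccc2)c(OCc2ccccc2)cc(OCc2ccccc2)cc1OCc1ccccc1 | intermediate
6 | {2,4,6-tris(benzyloxy)-3-[2,4,6-tris(benzyloxy)phenyl]benzylidene}dimethylammonium dichlorophosphate | C[N+](C)=Cc1c(OCc2ccccc2)cc(OCc2ccccc2)c(-c2c(OCc3ccccc3)cc(OCc3ccccc3)cc2OCc2ccccc2)c1OCc1ccccc1.[O-]P(=O)(Cl)Cl | intermediate (not isolated)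
7 | 2,4,6-tris(benzyloxy)-3-[2,4,6-tris(benzyloxy)phenyl]benzaldehyde | O=Cc1c(OCc2ccccc2)cc(OCc2ccccc2)c(-c2c(OCc3ccccc3)cc(OCc3ccccc3)cc2OCc2ccccc2)c1OCc1ccccc1 | intermediate
8 | triethyl phosphonoacetate | CCOC(=O)CP(=O)(OCC)OCC | starting material
9 | ethyl 2-diazo-2-(diethoxyphosphoryl)acetate | CCOC(=O)C(=[N+]=[N-])P(=O)(OCC)OCC | intermediate
10 | benzyl alcohol | OCc1ccccc1 | starting material
11 | racemic ethyl 2-(benzyloxy)-2-(diethoxyphosphoryl)acetate | CCOC(=O)C(OCc1ccccc1)P(=O)(OCC)OCC | intermediate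
12 | ethyl (Z)-2-(benzyloxy)-3-{2,4,6-tris(benzyloxy)-3-[2,4,6-tris(benzyloxy)phenyl]phenyl}prop-2-enoate | CCOC(=O)/C(OCc1ccccc1)=C/c1c(OCc2ccccc2)cc(OCc2ccccc2)c(-c2c(OCc3ccccc3)cc(OCc3ccccc3)cc2OCc2ccccc2)c1OCc1ccccc1 | intermediate
13 | (Z)-2-(benzyloxy)-3-{2,4,6-tris(benzyloxy)-3-[2,4,6-tris(benzyloxy)phenyl]phenyl}prop-2-en-1-ol | OC/C(OCc1ccccc1)=C/c1c(OCc2ccccc2)cc(OCc2ccccc2)c(-c2c(OCc3ccccc3)cc(OCc3ccccc3)cc2OCc2ccccc2)c1OCc1ccccc1 | intermediate
14 | (Z)-2-(benzyloxy)-3-{2,4,6-tris(benzyloxy)-3-[2,4,6-tris(benzyloxy)phenyl]phenyl}prop-2-enal | O=C/C(OCc1ccccc1)=C/c1c(OCc2ccccc2)cc(OCc2ccccc2)c(-c2c(OCc3ccccc3)cc(OCc3ccccc3)cc2OCc2ccccc2)c1OCc1ccccc1 | intermediate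
15 | ethynylmagnesium bromide | C#C[Mg]Br | starting material
16 | pivaloyl chloride | CC(C)(C)C(=O)Cl | starting material
17 | bromomagnesium alkoxide of racemic (Z)-4-(benzyloxy)-5-{2,4,6-tris(benzyloxy)-3-[2,4,6-tris(benzyloxy)phenyl]phenyl}pent-4-en-1-yn-3-ol | C#CC(O[Mg]Br)/C(OCc1ccccc1)=C/c1c(OCc2ccccc2)cc(OCc2ccccc2)c(-c2c(OCc3ccccc3)cc(OCc3ccccc3)cc2OCc2ccccc2)c1OCc1ccccc1 | intermediate (not isolated)
18 | racemic (Z)-4-(benzyloxy)-5-{2,4,6-tris(benzyloxy)-3-[2,4,6-tris(benzyloxy)phenyl]phenyl}pent-4-en-1-yn-3-yl pivalate | C#CC(OC(=O)C(C)(C)C)/C(OCc1ccccc1)=C/c1c(OCc2ccccc2)cc(OCc2ccccc2)c(-c2c(OCc3ccccc3)cc(OCc3ccccc3)cc2OCc2ccccc2)c1OCc1ccccc1 | intermediate (key-step precursor)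
19 | carbon monoxide | [C-]#[O+] | starting material
20 | (3E,5Z)-5-(benzyloxy)-1-oxo-6-{2,4,6-tris(benzyloxy)-3-[2,4,6-tris(benzyloxy)phenyl]phenyl}hexa-1,3,5-trien-3-yl pivalate (dienylketene) | O=C=C/C(OC(=O)C(C)(C)C)=C\C(OCc1ccccc1)=C\c1c(OCc2ccccc2)cc(OCc2ccccc2)c(-c2c(OCc3ccccc3)cc(OCc3ccccc3)cc2OCc2ccccc2)c1OCc1ccccc1 | intermediate (not isolated)
21 | racemic 5-(benzyloxy)-3-oxo-4-{2,4,6-tris(benzyloxy)-3-[2,4,6-tris(benzyloxy)phenyl]phenyl}cyclohexa-1,5-dien-1-yl pivalate (cyclohexadienone) | O=C1C=C(OC(=O)C(C)(C)C)C=C(OCc2ccccc2)C1c1c(OCc2ccccc2)cc(OCc2ccccc2)c(-c2c(OCc3ccccc3)cc(OCc3ccccc3)cc2OCc2ccccc2)c1OCc1ccccc1 | intermediate (not isolated)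
22 | 3-(benzyloxy)-5-(pivaloyloxy)-2-{2,4,6-tris(benzyloxy)-3-[2,4,6-tris(benzyloxy)phenyl]phenyl}phenol | Oc1cc(OC(=O)C(C)(C)C)cc(OCc2ccccc2)c1-c1c(OCc2ccccc2)cc(OCc2ccccc2)c(-c2c(OCc3ccccc3)cc(OCc3ccccc3)cc2OCc2ccccc2)c1OCc1ccccc1 | intermediate (key-step product)
23 | 3-(benzyloxy)-5-(pivaloyloxy)-2-{2,4,6-tris(benzyloxy)-3-[2,4,6-tris(benzyloxy)phenyl]phenyl}phenyl hydrogen sulfate | O=S(=O)(O)Oc1cc(OC(=O)C(C)(C)C)cc(OCc2ccccc2)c1-c1c(OCc2ccccc2)cc(OCc2ccccc2)c(-c2c(OCc3ccccc3)cc(OCc3ccccc3)cc2OCc2ccccc2)c1OCc1ccccc1 | intermediate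
24 | 3-(benzyloxy)-5-hydroxy-2-{2,4,6-tris(benzyloxy)-3-[2,4,6-tris(benzyloxy)phenyl]phenyl}phenyl hydrogen sulfate | O=S(=O)(O)Oc1cc(O)cc(OCc2ccccc2)c1-c1c(OCc2ccccc2)cc(OCc2ccccc2)c(-c2c(OCc3ccccc3)cc(OCc3ccccc3)cc2OCc2ccccc2)c1OCc1ccccc1 | intermediate
25 | 3,5-dihydroxy-2-[2,4,6-trihydroxy-3-(2,4,6-trihydroxyphenyl)phenyl]phenyl hydrogen sulfate (CNP0244954.0) | O=S(=O)(O)Oc1cc(O)cc(O)c1-c1c(O)cc(O)c(-c2c(O)cc(O)cc2O)c1O | target

**Step count**

Total step count: 14.
Longest linear sequence: 12 steps (1–4, then 7–14, from phloroglucinol). Steps 5 and 6 form a two-step side branch that joins at step 7.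

**Steps most likely to fail**

**Step 11.**
- Risk: closure onto the crowded, aryl-bearing enol-ether terminus may be too slow. Ionisation of the doubly activated pivalate, the competing 1,3-acyloxy shift, or carbene cyclisation without CO uptake could then overtake carbonylation.
- Fallback: it sets out from 5 and comes back to the route at 25. Ring A is no longer built but brought in as a differentiated phloroglucinol.
- Ring B–C partner: compound 5 is mono-iodinated with a slight deficit of NIS to 3-iodo-2,2',4,4',6,6'-hexakis(benzyloxy)-1,1'-biphenyl F1.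
- Ring A partner: commercial 3,5-bis(benzyloxy)phenol (Oc1cc(OCc2ccccc2)cc(OCc2ccccc2)c1) is protected with MOMCl and i-Pr2NEt as 1,3-bis(benzyloxy)-5-(methoxymethoxy)benzene F2. Directed ortho-metalation with n-BuLi next to the acetal oxygen gives [2,4-bis(benzyloxy)-6-(methoxymethoxy)phenyl]lithium F3, and ZnCl2 converts this into [2,4-bis(benzyloxy)-6-(methoxymethoxy)phenyl]zinc chloride F4.
- Coupling: Negishi coupling of F4 with F1 (Pd2(dba)3, RuPhos, THF, 70 °C) should form the ring A–ring B bond and give 1,5-bis(benzyloxy)-3-(methoxymethoxy)-2-Ar-benzene F5.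
- Completion: HCl in MeOH/THF frees the single phenol 3,5-bis(benzyloxy)-2-Ar-phenol F6, and SO3·pyridine gives 3,5-bis(benzyloxy)-2-Ar-phenyl hydrogen sulfate F7. Hydrogenolysis of its eight benzyl ethers under the conditions of step 14 leads to 25.

**Step 4.**
- Risk: the twisted biaryl axis insulates the two rings electronically, so a second formylation on the untouched ring may compete with the first and erode mono-selectivity.
- Fallback: it sets out from 3 and 4 and comes back at 7. It installs the formyl group before the rings are joined, which also makes step 3 unnecessary.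
- Electrophile: compound 3 is formylated with POCl3/DMF, where the only ring present is deactivated after one attack. This passes through [2,4,6-tris(benzyloxy)benzylidene]dimethylammonium dichlorophosphate F8 to 2,4,6-tris(benzyloxy)benzaldehyde F9. NBS in CH2Cl2 brominates one of its two equivalent free positions to give 3-bromo-2,4,6-tris(benzyloxy)benzaldehyde F10.
- Nucleophile: iodide 4 undergoes iodine–lithium exchange with n-BuLi at −78 °C to [2,4,6-tris(benzyloxy)phenyl]lithium F11, and ZnCl2 gives [2,4,6-tris(benzyloxy)phenyl]zinc chloride F12.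
- Coupling: Negishi coupling of F12 with F10 (Pd2(dba)3, RuPhos, THF, 70 °C), which tolerates the aldehyde, should deliver 7.

**Step 7.**
- Risk: addition of the hindered phosphonate anion to the electron-rich, doubly ortho-substituted aldehyde may be sluggish, and the E/Z selectivity of the elimination may be poor.
- Fallback: it sets out from 7 and comes back at 12. It replaces the olefination by aldol addition and base-induced elimination.
- Aldol: the LiN(i-Pr)2 enolate of commercial ethyl 2-(benzyloxy)acetate (CCOC(=O)COCc1ccccc1) is added to 7 at −78 °C to give ethyl 2-(benzyloxy)-3-hydroxy-3-Ar-propanoate F13 as a mixture of diastereomers.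
- Elimination: MsCl and Et3N convert F13 into ethyl 2-(benzyloxy)-3-(methylsulfonyloxy)-3-Ar-propanoate F14. DBU eliminates this in the same flask by an E1cB pathway whose carbanion forgets the aldol configuration, so both diastereomers should funnel into the more stable Z ester 12.

**Further compounds**

F1 | step 11 | 3-iodo-2,2',4,4',6,6'-hexakis(benzyloxy)-1,1'-biphenyl | Ic1c(OCc2ccccc2)cc(OCc2ccccc2)c(-c2c(OCc3ccccc3)cc(OCc3ccccc3)cc2OCc2ccccc2)c1OCc1ccccc1
F2 | step 11 | 1,3-bis(benzyloxy)-5-(methoxymethoxy)benzene | COCOc1cc(OCc2ccccc2)cc(OCc2ccccc2)c1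
F3 | step 11 | [2,4-bis(benzyloxy)-6-(methoxymethoxy)phenyl]lithium | [Li]c1c(OCOC)cc(OCc2ccccc2)cc1OCc1ccccc1
F4 | step 11 | [2,4-bis(benzyloxy)-6-(methoxymethoxy)phenyl]zinc chloride | Cl[Zn]c1c(OCOC)cc(OCc2ccccc2)cc1OCc1ccccc1
F5 | step 11 | 1,5-bis(benzyloxy)-3-(methoxymethoxy)-2-{2,4,6-tris(benzyloxy)-3-[2,4,6-tris(benzyloxy)phenyl]phenyl}benzene | COCOc1cc(OCc2ccccc2)cc(OCc2ccccc2)c1-c1c(OCc2ccccc2)cc(OCc2ccccc2)c(-c2c(OCc3ccccc3)cc(OCc3ccccc3)cc2OCc2ccccc2)c1OCc1ccccc1
F6 | step 11 | 3,5-bis(benzyloxy)-2-{2,4,6-tris(benzyloxy)-3-[2,4,6-tris(benzyloxy)phenyl]phenyl}phenol | Oc1cc(OCc2ccccc2)cc(OCc2ccccc2)c1-c1c(OCc2ccccc2)cc(OCc2ccccc2)c(-c2c(OCc3ccccc3)cc(OCc3ccccc3)cc2OCc2ccccc2)c1OCc1ccccc1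
F7 | step 11 | 3,5-bis(benzyloxy)-2-{2,4,6-tris(benzyloxy)-3-[2,4,6-tris(benzyloxy)phenyl]phenyl}phenyl hydrogen sulfate | O=S(=O)(O)Oc1cc(OCc2ccccc2)cc(OCc2ccccc2)c1-c1c(OCc2ccccc2)cc(OCc2ccccc2)c(-c2c(OCc3ccccc3)cc(OCc3ccccc3)cc2OCc2ccccc2)c1OCc1ccccc1
F8 | step 4 | [2,4,6-tris(benzyloxy)benzylidene]dimethylammonium dichlorophosphate | C[N+](C)=Cc1c(OCc2ccccc2)cc(OCc2ccccc2)cc1OCc1ccccc1.[O-]P(=O)(Cl)Cl
F9 | step 4 | 2,4,6-tris(benzyloxy)benzaldehyde | O=Cc1c(OCc2ccccc2)cc(OCc2ccccc2)cc1OCc1ccccc1
F10 | step 4 | 3-bromo-2,4,6-tris(benzyloxy)benzaldehyde | O=Cc1c(OCc2ccccc2)cc(OCc2ccccc2)c(Br)c1OCc1ccccc1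
F11 | step 4 | [2,4,6-tris(benzyloxy)phenyl]lithium | [Li]c1c(OCc2ccccc2)cc(OCc2ccccc2)cc1OCc1ccccc1
F12 | step 4 | [2,4,6-tris(benzyloxy)phenyl]zinc chloride | Cl[Zn]c1c(OCc2ccccc2)cc(OCc2ccccc2)cc1OCc1ccccc1
F13 | step 7 | ethyl 2-(benzyloxy)-3-hydroxy-3-{2,4,6-tris(benzyloxy)-3-[2,4,6-tris(benzyloxy)phenyl]phenyl}propanoate (mixture of diastereomers) | CCOC(=O)C(OCc1ccccc1)C(O)c1c(OCc2ccccc2)cc(OCc2ccccc2)c(-c2c(OCc3ccccc3)cc(OCc3ccccc3)cc2OCc2ccccc2)c1OCc1ccccc1
F14 | step 7 | ethyl 2-(benzyloxy)-3-(methylsulfonyloxy)-3-{2,4,6-tris(benzyloxy)-3-[2,4,6-tris(benzyloxy)phenyl]phenyl}propanoate (mixture of diastereomers) | CCOC(=O)C(OCc1ccccc1)C(OS(C)(=O)=O)c1c(OCc2ccccc2)cc(OCc2ccccc2)c(-c2c(OCc3ccccc3)cc(OCc3ccccc3)cc2OCc2ccccc2)c1OCc1ccccc1
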